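**Plan**

- Retrosynthesis: the five MOM ethers are removed last. Before that the C3'–CH3 bond is cut (methyl Grignard on a C3' ketone), then C3'–C4' (4-methylpent-3-enyl Grignard on a C3' aldehyde), then O1–C8a and C2–C3 of ring C (fluoride displacement and enolate acylation), then C4–C4a (aryllithium on a lactone) and the C6–prenyl bond.
- Forward: ring A (5-fluororesorcinol) is protected, prenylated between its oxygens and lithiated next to fluorine. The aryllithium opens a silylated (S)-hydroxymethyl-butyrolactone, ring B enters as an acylimidazole on the ketone enolate, and ring C closes by intramolecular SNAr; the fluorine fixes the prenyl group at C6.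
- The silyl ether is then converted into the C3' aldehyde and, by Grignard addition and reoxidation, into the 4-methylpent-3-enyl ketone.
- Enabling feature: the tertiary carbinol C3' of the chain on C3 of ring C sits next to the oxygen-bearing stereocentre C2'. A C3' ketone and the C2' ether oxygen can therefore hold magnesium in a five-membered chelate that distinguishes the two faces, although methyl and 4-methylpent-3-enyl are sterically alike.
- Stereochemistry: C2' (S) is C5 of the chiral-pool lactone and none of its bonds is broken; C3' (R) is set by chelation-controlled addition of MeMgBr.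

Key step: step 13

Locants: atoms of the 4H-chromen-4-one (rings A and C) carry plain numbers, the chain on C3 is numbered C1' to C8' from the ring, and ring B positions carry double primes.

**Route**

Step 1
Reactants: 1 5-fluorobenzene-1,3-diol
Product: 2 1-fluoro-3,5-bis(methoxymethoxy)benzene
Conditions: MOMCl, i-Pr2NEt, CH2Cl2, 0 °C → rt
Reagents that add atoms: chloromethyl methyl ether (MOMCl), COCCl
Why: Twofold O-alkylation of the phenols by the α-chloro ether (Williamson-type etherification) should give the bis-acetal, whose oxygens later direct metalation and which withstands every basic step that follows.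

Step 2
Reactants: 2 1-fluoro-3,5-bis(methoxymethoxy)benzene; 3 1-bromo-3-methylbut-2-ene (prenyl bromide)
Product: 5 5-fluoro-1,3-bis(methoxymethoxy)-2-(3-methylbut-2-en-1-yl)benzene, via aryllithium 4 (not isolated)
Conditions: n-BuLi, THF, −78 → −40 °C; then 3, −78 °C → rt
Reagents that add atoms: none
Why: Directed ortho-metalation should occur at the carbon flanked by both OMOM groups, where lithium is held by two acetal oxygens, and the aryllithium, which has no fluorine next to it and so cannot lose LiF, is then alkylated by the allylic bromide at its primary carbon (SN2).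

Step 3
Reactants: 6 (5S)-5-(hydroxymethyl)oxolan-2-one [(S)-5-(hydroxymethyl)dihydrofuran-2(3H)-one]
Product: 7 (5S)-5-{[tert-butyl(diphenyl)silyl]oxymethyl}oxolan-2-one
Conditions: TBDPSCl, imidazole, DMF, 0 °C → rt
Reagents that add atoms: tert-butyl(chloro)diphenylsilane (TBDPSCl), CC(C)(C)[Si](Cl)(c1ccccc1)c1ccccc1
Why: Imidazole-promoted silylation of the primary alcohol leaves the stereocentre (lactone C5, the later C2') untouched and gives a silyl ether that survives organolithium, amide base and carbonate.

Step 4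
Reactants: 5 5-fluoro-1,3-bis(methoxymethoxy)-2-(3-methylbut-2-en-1-yl)benzene; 7 (5S)-5-{[tert-butyl(diphenyl)silyl]oxymethyl}oxolan-2-one
Product: 9 (4S)-5-{[tert-butyl(diphenyl)silyl]oxy}-1-[6-fluoro-2,4-bis(methoxymethoxy)-3-(3-methylbut-2-en-1-yl)phenyl]-4-hydroxypentan-1-one, via aryllithium 8 (not isolated)
Conditions: n-BuLi, THF, −78 °C; then 7, THF, −78 °C; aq. NH4Cl
Reagents that add atoms: none
Why: A second directed ortho-metalation can only take the two equivalent ring positions between fluorine and OMOM, and the hindered aryllithium then undergoes nucleophilic acyl substitution at the lactone carbonyl, the lithium lactolate being stable at −78 °C so that one aryl group adds and the ring opens on work-up to the γ-hydroxy ketone with the C2' centre unchanged.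

Step 5
Reactants: 9 (4S)-5-{[tert-butyl(diphenyl)silyl]oxy}-1-[6-fluoro-2,4-bis(methoxymethoxy)-3-(3-methylbut-2-en-1-yl)phenyl]-4-hydroxypentan-1-one
Product: 10 (4S)-5-{[tert-butyl(diphenyl)silyl]oxy}-1-[6-fluoro-2,4-bis(methoxymethoxy)-3-(3-methylbut-2-en-1-yl)phenyl]-4-(methoxymethoxy)pentan-1-one
Conditions: MOMCl, i-Pr2NEt, CH2Cl2, 0 °C → rt
Reagents that add atoms: chloromethyl methyl ether (MOMCl), COCCl
Why: Etherification of the secondary alcohol with MOMCl and a hindered amine traps the open-chain form of the hydroxy ketone and installs the bidentate acetal needed for chelation in step 13.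

Step 6
Reactants: 11 2,4-dihydroxybenzoic acid
Product: 13 2,4-bis(methoxymethoxy)benzoic acid, via methoxymethyl ester 12 (not isolated)
Conditions: NaH, MOMCl, DMF, 0 °C → rt; then NaOH, MeOH–H2O, 50 °C; cold 1 M HCl to pH 4
Reagents that add atoms: chloromethyl methyl ether (MOMCl), COCCl; sodium hydroxide (its oxygen ends in the carboxyl group), [Na+].[OH-]
Why: Exhaustive O-alkylation of the sodium salts followed by saponification in the same flask (acyl–oxygen cleavage of the methoxymethyl ester) should give the acid, since aryl MOM ethers are inert to hydroxide.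

Step 7
Reactants: 10 (4S)-5-{[tert-butyl(diphenyl)silyl]oxy}-1-[6-fluoro-2,4-bis(methoxymethoxy)-3-(3-methylbut-2-en-1-yl)phenyl]-4-(methoxymethoxy)pentan-1-one; 13 2,4-bis(methoxymethoxy)benzoic acid
Product: 16 2-[(2S)-3-{[tert-butyl(diphenyl)silyl]oxy}-2-(methoxymethoxy)propyl]-1-[2,4-bis(methoxymethoxy)phenyl]-3-[6-fluoro-2,4-bis(methoxymethoxy)-3-(3-methylbut-2-en-1-yl)phenyl]propane-1,3-dione (C2 epimers and enol forms), via acylimidazole 14 (not isolated), via lithium enolate 15 (not isolated)
Conditions: 13, CDI, THF, rt; 10, LiN(SiMe3)2 (3.3 equiv), THF, −78 °C; combine, −78 → 0 °C; aq. NH4Cl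
Reagents that add atoms: none
Why: Crossed Claisen-type C-acylation of the lithium enolate by the acylimidazole, an acyl donor made without acid and less prone to O-acylation than an acid chloride, should give the 2-substituted 1,3-diketone, the extra base covering the imidazole released and the acidic product.

Step 8
Reactants: 16 the 1,3-diketone of step 7
Product: 17 2-[2,4-bis(methoxymethoxy)phenyl]-3-[(2S)-3-{[tert-butyl(diphenyl)silyl]oxy}-2-(methoxymethoxy)propyl]-5,7-bis(methoxymethoxy)-6-(3-methylbut-2-en-1-yl)-4H-chromen-4-one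
Conditions: K2CO3, DMF, 80 °C
Reagents that add atoms: none
Why: Intramolecular nucleophilic aromatic substitution (addition–elimination): the diketone enolate oxygen on the ring B side attacks the fluorine-bearing carbon, activated by the ortho carbonyl, and closes the six-membered pyranone ring C, with the prenyl group necessarily at C6 because the fluorine marks C8a.

Step 9
Reactants: 17 the silylated flavone of step 8
Product: 18 2-[2,4-bis(methoxymethoxy)phenyl]-3-[(2S)-3-hydroxy-2-(methoxymethoxy)propyl]-5,7-bis(methoxymethoxy)-6-(3-methylbut-2-en-1-yl)-4H-chromen-4-one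
Conditions: Bu4NF, AcOH, THF, 0 °C → rt
Reagents that add atoms: none
Why: Fluoride-induced cleavage of the silicon–oxygen bond, buffered with acetic acid so that the pyranone is not opened by alkoxide, should free the primary alcohol while all MOM ethers stay.

Step 10
Reactants: 18 the primary alcohol of step 9
Product: 19 (2S)-3-{2-[2,4-bis(methoxymethoxy)phenyl]-5,7-bis(methoxymethoxy)-6-(3-methylbut-2-en-1-yl)-4-oxo-4H-chromen-3-yl}-2-(methoxymethoxy)propanal
Conditions: Dess–Martin periodinane, CH2Cl2, 0 °C → rt; used crude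
Reagents that add atoms: none
Why: Dess–Martin oxidation converts the primary alcohol to the aldehyde under nearly neutral conditions, which should keep the α-alkoxy stereocentre C2' from epimerising.

Step 11
Reactants: 19 the aldehyde of step 10; 20 5-bromo-2-methylpent-2-ene
Product: 22 2-[2,4-bis(methoxymethoxy)phenyl]-3-[(2S)-3-hydroxy-2-(methoxymethoxy)-7-methyloct-6-en-1-yl]-5,7-bis(methoxymethoxy)-6-(3-methylbut-2-en-1-yl)-4H-chromen-4-one (both C3' epimers), via Grignard reagent 21 (not isolated)
Conditions: 20, Mg, THF, rt → 40 °C; then 19, THF, −78 °C; aq. NH4Cl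
Reagents that add atoms: none
Why: Grignard 1,2-addition to the aldehyde, which is far more electrophilic than the C4 carbonyl of ring C at −78 °C, joins C3' to C4'; the configuration of the new carbinol is irrelevant because it is oxidised in the next step.

Step 12
Reactants: 22 the C3' carbinol of step 11
Product: 23 2-[2,4-bis(methoxymethoxy)phenyl]-5,7-bis(methoxymethoxy)-3-[(2S)-2-(methoxymethoxy)-7-methyl-3-oxooct-6-en-1-yl]-6-(3-methylbut-2-en-1-yl)-4H-chromen-4-one
Conditions: Dess–Martin periodinane, CH2Cl2, 0 °C → rt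
Reagents that add atoms: none
Why: Dess–Martin oxidation takes both C3' epimers to the single α-alkoxy ketone without base, so C2' should stay (S).

Step 13
Reactants: 23 the C3' ketone of step 12; 24 methylmagnesium bromide
Product: 25 2-[2,4-bis(methoxymethoxy)phenyl]-3-[(2S,3R)-3-hydroxy-2-(methoxymethoxy)-3,7-dimethyloct-6-en-1-yl]-5,7-bis(methoxymethoxy)-6-(3-methylbut-2-en-1-yl)-4H-chromen-4-one
Conditions: MeMgBr (3 M in Et2O, 3 equiv), THF, −78 °C; aq. NH4Cl
Reagents that add atoms: none
Why: Magnesium binds the C3' carbonyl oxygen and the C2' acetal oxygen of the MOM ether in a five-membered chelate, which activates the ketone and locks the C2'–C3' rotamer, and methyl is then transferred to the carbonyl carbon in a 1,2-addition. The closest known reaction type is the chelation-controlled (Cram cyclic model) Grignard addition to α-alkoxymethoxy ketones in THF at low temperature. No ring is closed; only the C3'–CH3 bond and the C3' stereocentre form. The new centre is controlled by the (S)-C2' centre: in the chelate the C1' methylene carrying the flavone shields one face, so methyl enters from the face of the C2' hydrogen and, with the 4-methylpent-3-enyl group already on the ketone, the (3'R) carbinol of the (2'S,3'R) pair should result. The step needs diastereofacial selectivity and chemoselectivity against the C4 carbonyl and C2 of ring C; the first is secured by the bidentate MOM ether, the second by chelate activation of the aliphatic ketone at −78 °C against a vinylogous ester carbonyl flanked by the 5-OMOM group and the C3 substituent.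

Step 14
Reactants: 25 the pentakis(methoxymethyl) ether of step 13
Product: 26 2-(2,4-dihydroxyphenyl)-3-[(2S,3R)-2,3-dihydroxy-3,7-dimethyloct-6-en-1-yl]-5,7-dihydroxy-6-(3-methylbut-2-en-1-yl)-4H-chromen-4-one (CNP0113932.1)
Conditions: 3 M HCl (aq.), MeOH, 45 °C
Reagents that add atoms: none
Why: Acid-catalysed acetal exchange with methanol removes the four aryl and the one alkyl MOM ether as dimethoxymethane; methanol in large excess should capture the methoxymethyl cation before the neighbouring C3' hydroxyl can, and the dilute acid at moderate temperature should leave both trisubstituted alkenes and the two stereocentres alone.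

**Compound list**

1 | 5-fluorobenzene-1,3-diol | Oc1cc(O)cc(F)c1 | starting material
2 | 1-fluoro-3,5-bis(methoxymethoxy)benzene | COCOc1cc(F)cc(OCOC)c1 | intermediate
3 | 1-bromo-3-methylbut-2-ene | CC(C)=CCBr | starting material
4 | [4-fluoro-2,6-bis(methoxymethoxy)phenyl]lithium (not isolated) | [Li]c1c(OCOC)cc(F)cc1OCOC | intermediate
5 | 5-fluoro-1,3-bis(methoxymethoxy)-2-(3-methylbut-2-en-1-yl)benzene | CC(C)=CCc1c(OCOC)cc(F)cc1OCOC | intermediate
6 | (5S)-5-(hydroxymethyl)oxolan-2-one | O=C1CC[C@@H](CO)O1 | starting material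
7 | (5S)-5-{[tert-butyl(diphenyl)silyl]oxymethyl}oxolan-2-one | O=C1CC[C@@H](CO[Si](c2ccccc2)(c2ccccc2)C(C)(C)C)O1 | intermediate
8 | [6-fluoro-2,4-bis(methoxymethoxy)-3-(3-methylbut-2-en-1-yl)phenyl]lithium (not isolated) | [Li]c1c(F)cc(OCOC)c(CC=C(C)C)c1OCOC | intermediate
9 | (4S)-5-{[tert-butyl(diphenyl)silyl]oxy}-1-[6-fluoro-2,4-bis(methoxymethoxy)-3-(3-methylbut-2-en-1-yl)phenyl]-4-hydroxypentan-1-one | CC(C)=CCc1c(OCOC)cc(F)c(C(=O)CC[C@H](O)CO[Si](c2ccccc2)(c2ccccc2)C(C)(C)C)c1OCOC | intermediate
10 | (4S)-5-{[tert-butyl(diphenyl)silyl]oxy}-1-[6-fluoro-2,4-bis(methoxymethoxy)-3-(3-methylbut-2-en-1-yl)phenyl]-4-(methoxymethoxy)pentan-1-one | CC(C)=CCc1c(OCOC)cc(F)c(C(=O)CC[C@H](OCOC)CO[Si](c2ccccc2)(c2ccccc2)C(C)(C)C)c1OCOC | intermediate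
11 | 2,4-dihydroxybenzoic acid | O=C(O)c1ccc(O)cc1O | starting material
12 | methoxymethyl 2,4-bis(methoxymethoxy)benzoate (not isolated) | COCOC(=O)c1ccc(OCOC)cc1OCOC | intermediate
13 | 2,4-bis(methoxymethoxy)benzoic acid | COCOc1ccc(C(=O)O)c(OCOC)c1 | intermediate
14 | [2,4-bis(methoxymethoxy)phenyl](1H-imidazol-1-yl)methanone (not isolated) | COCOc1ccc(C(=O)n2ccnc2)c(OCOC)c1 | intermediate
15 | lithium (Z)-enolate of ketone 10 (not isolated) | [Li]O/C(=C\C[C@H](OCOC)CO[Si](c1ccccc1)(c1ccccc1)C(C)(C)C)c1c(F)cc(OCOC)c(CC=C(C)C)c1OCOC | intermediate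
16 | 2-[(2S)-3-{[tert-butyl(diphenyl)silyl]oxy}-2-(methoxymethoxy)propyl]-1-[2,4-bis(methoxymethoxy)phenyl]-3-[6-fluoro-2,4-bis(methoxymethoxy)-3-(3-methylbut-2-en-1-yl)phenyl]propane-1,3-dione (C2 epimers) | CC(C)=CCc1c(OCOC)cc(F)c(C(=O)C(C[C@H](OCOC)CO[Si](c2ccccc2)(c2ccccc2)C(C)(C)C)C(=O)c2ccc(OCOC)cc2OCOC)c1OCOC | intermediate
17 | 2-[2,4-bis(methoxymethoxy)phenyl]-3-[(2S)-3-{[tert-butyl(diphenyl)silyl]oxy}-2-(methoxymethoxy)propyl]-5,7-bis(methoxymethoxy)-6-(3-methylbut-2-en-1-yl)-4H-chromen-4-one | CC(C)=CCc1c(OCOC)cc2oc(-c3ccc(OCOC)cc3OCOC)c(C[C@H](OCOC)CO[Si](c3ccccc3)(c3ccccc3)C(C)(C)C)c(=O)c2c1OCOC | intermediate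
18 | 2-[2,4-bis(methoxymethoxy)phenyl]-3-[(2S)-3-hydroxy-2-(methoxymethoxy)propyl]-5,7-bis(methoxymethoxy)-6-(3-methylbut-2-en-1-yl)-4H-chromen-4-one | CC(C)=CCc1c(OCOC)cc2oc(-c3ccc(OCOC)cc3OCOC)c(C[C@H](OCOC)CO)c(=O)c2c1OCOC | intermediate
19 | (2S)-3-{2-[2,4-bis(methoxymethoxy)phenyl]-5,7-bis(methoxymethoxy)-6-(3-methylbut-2-en-1-yl)-4-oxo-4H-chromen-3-yl}-2-(methoxymethoxy)propanal | CC(C)=CCc1c(OCOC)cc2oc(-c3ccc(OCOC)cc3OCOC)c(C[C@H](OCOC)C=O)c(=O)c2c1OCOC | intermediate
20 | 5-bromo-2-methylpent-2-ene | CC(C)=CCCBr | starting material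
21 | (4-methylpent-3-en-1-yl)magnesium bromide (not isolated) | CC(C)=CCC[Mg]Br | intermediate
22 | 2-[2,4-bis(methoxymethoxy)phenyl]-3-[(2S)-3-hydroxy-2-(methoxymethoxy)-7-methyloct-6-en-1-yl]-5,7-bis(methoxymethoxy)-6-(3-methylbut-2-en-1-yl)-4H-chromen-4-one (both C3' epimers) | CC(C)=CCCC(O)[C@@H](OCOC)Cc1c(-c2ccc(OCOC)cc2OCOC)oc2cc(OCOC)c(CC=C(C)C)c(OCOC)c2c1=O | intermediate
23 | 2-[2,4-bis(methoxymethoxy)phenyl]-5,7-bis(methoxymethoxy)-3-[(2S)-2-(methoxymethoxy)-7-methyl-3-oxooct-6-en-1-yl]-6-(3-methylbut-2-en-1-yl)-4H-chromen-4-one | CC(C)=CCCC(=O)[C@@H](OCOC)Cc1c(-c2ccc(OCOC)cc2OCOC)oc2cc(OCOC)c(CC=C(C)C)c(OCOC)c2c1=O | intermediate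
24 | methylmagnesium bromide | C[Mg]Br | starting material
25 | 2-[2,4-bis(methoxymethoxy)phenyl]-3-[(2S,3R)-3-hydroxy-2-(methoxymethoxy)-3,7-dimethyloct-6-en-1-yl]-5,7-bis(methoxymethoxy)-6-(3-methylbut-2-en-1-yl)-4H-chromen-4-one | CC(C)=CCC[C@@](C)(O)[C@@H](OCOC)Cc1c(-c2ccc(OCOC)cc2OCOC)oc2cc(OCOC)c(CC=C(C)C)c(OCOC)c2c1=O | intermediate
26 | 2-(2,4-dihydroxyphenyl)-3-[(2S,3R)-2,3-dihydroxy-3,7-dimethyloct-6-en-1-yl]-5,7-dihydroxy-6-(3-methylbut-2-en-1-yl)-4H-chromen-4-one | CC(C)=CCC[C@@](C)(O)[C@@H](O)Cc1c(-c2ccc(O)cc2O)oc2cc(O)c(CC=C(C)C)c(O)c2c1=O | target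

**Step count and risks**

Total step count: 14. Longest linear sequence: 12 steps (steps 1, 2, 4, 5, 7, 8, 9, 10, 11, 12, 13 and 14, from 1 to 26).

Steps most likely to fail:

1. Step 7. The hindered enolate may be acylated at oxygen instead of carbon, giving an enol ester, or may simply be reprotonated by the imidazole present, returning the ketone. The fallback replaces acyl transfer by an aldol addition, in which only carbon can bond. It sets out from ketone 10 through its enolate 15. Commercial 2,4-dihydroxybenzaldehyde F1 is converted with NaH and MOMCl in DMF into 2,4-bis(methoxymethoxy)benzaldehyde F2. F2 is added to enolate 15 at −78 °C to give the β-hydroxy ketone aldol adduct F3 as a mixture of diastereomers. Oxidation of F3 with Dess–Martin periodinane in CH2Cl2 then gives the 1,3-diketone, and the route is rejoined at 16.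

2. Step 4. The basic, hindered aryllithium may take a proton from the α-methylene of the lactone instead of adding, which returns arene 5. A lactolate that collapses early may take up a second aryl group. Warming may let aryllithium 8 lose LiF to an aryne. The fallback changes the electrophile and the order of protection. It sets out from lactone 7, which is opened with Me2AlN(OMe)Me (from AlMe3 and MeNHOMe·HCl, CH2Cl2) to (4S)-5-{[tert-butyl(diphenyl)silyl]oxy}-4-hydroxy-N-methoxy-N-methylpentanamide F4. MOMCl and i-Pr2NEt convert F4 into (4S)-5-{[tert-butyl(diphenyl)silyl]oxy}-N-methoxy-4-(methoxymethoxy)-N-methylpentanamide F5. Aryllithium 8, made from 5 as before and kept at −78 °C, adds once to this less acidic amide through a stable chelated adduct. The route is rejoined at ketone 10, and step 5 is then not needed.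

3. Step 2. Deprotonation may compete at the positions between fluorine and OMOM. An aryllithium with fluorine next to it would be alkylated to a regioisomer or would eliminate LiF on warming. The fallback fixes the site with a halogen instead of relying on relative acidity. It sets out from diol 1, which is iodinated between the hydroxyl groups (I2, NaHCO3, water, 0 °C) to 5-fluoro-2-iodobenzene-1,3-diol F6. Protection with MOMCl and i-Pr2NEt gives 5-fluoro-2-iodo-1,3-bis(methoxymethoxy)benzene F7. Iodine–lithium exchange with n-BuLi in THF at −78 °C, which is faster than any deprotonation, then gives the aryllithium. The route is rejoined at 4, which is alkylated with 3 to 5 as in step 2.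

**Further compounds**

F1 | step 7 | 2,4-dihydroxybenzaldehyde | O=Cc1ccc(O)cc1O
F2 | step 7 | 2,4-bis(methoxymethoxy)benzaldehyde | COCOc1ccc(C=O)c(OCOC)c1
F3 | step 7 | 3-[2,4-bis(methoxymethoxy)phenyl]-2-[(2S)-3-{[tert-butyl(diphenyl)silyl]oxy}-2-(methoxymethoxy)propyl]-1-[6-fluoro-2,4-bis(methoxymethoxy)-3-(3-methylbut-2-en-1-yl)phenyl]-3-hydroxypropan-1-one (diastereomers at C2 and C3) | CC(C)=CCc1c(OCOC)cc(F)c(C(=O)C(C[C@H](OCOC)CO[Si](c2ccccc2)(c2ccccc2)C(C)(C)C)C(O)c2ccc(OCOC)cc2OCOC)c1OCOC
F4 | step 4 | (4S)-5-{[tert-butyl(diphenyl)silyl]oxy}-4-hydroxy-N-methoxy-N-methylpentanamide | CON(C)C(=O)CC[C@H](O)CO[Si](c1ccccc1)(c1ccccc1)C(C)(C)C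
F5 | step 4 | (4S)-5-{[tert-butyl(diphenyl)silyl]oxy}-N-methoxy-4-(methoxymethoxy)-N-methylpentanamide | CON(C)C(=O)CC[C@H](OCOC)CO[Si](c1ccccc1)(c1ccccc1)C(C)(C)C
F6 | step 2 | 5-fluoro-2-iodobenzene-1,3-diol | Oc1cc(F)cc(O)c1I
F7 | step 2 | 5-fluoro-2-iodo-1,3-bis(methoxymethoxy)benzene | COCOc1cc(F)cc(OCOC)c1I
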